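**Retrosynthetic overview**
- The target is a 1H-pyrrole-2-carbaldehyde carrying a C19 chain on C5. C1'–C9' are saturated, and C10'=C11', C13'=C14' and C16'=C17' form an all-Z skipped triene. The strategy rests on the six carbons C11'–C16': the central Z-alkene C13'=C14' with its flanking CH2 groups C12' and C15' is a (Z)-hex-3-ene-1,6-diyl unit with an ylide carbon at each end.
- Last disconnection: the formyl carbon on the pyrrole ring (Vilsmeier–Haack) leads back to the 2-trienylpyrrole.
- Key disconnection: C10'=C11' and C16'=C17' are cut together, giving 10-(1H-pyrrol-2-yl)decanal, the (Z)-hexenediyl bis-phosphonium salt and propanal.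
- The aldehyde comes from pyrrole and monomethyl sebacate (C2-acylation, one LiAlH4 reduction of both carbonyl groups, oxidation). The bis-salt comes from (Z)-hex-3-ene-1,6-diol.
- No ring is formed; the pyrrole ring is bought intact.

Key step: step 7

Remark on the chemistry: side-chain carbons are numbered C1'–C19' from the pyrrole. The pyrrole N–H stays unprotected because its acidity is close to that of a phosphonium α-C–H, so proton exchange with ylide is reversible and is covered by excess bis-ylide. Monomethyl sebacate and (Z)-hex-3-ene-1,6-diol are taken as purchasable.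

**Route**

Step 1
Reactants: 1 monomethyl sebacate (10-methoxy-10-oxodecanoic acid)
Product: 2 methyl 10-oxo-10-(pyridin-2-ylsulfanyl)decanoate (S-2-pyridyl thioester)
Conditions: 2,2'-dipyridyl disulfide, PPh3, toluene, rt
Reagents that add atoms: 2,2'-dipyridyl disulfide, c1ccc(nc1)SSc1ccccn1
Why: The Mukaiyama redox condensation (PPh3/dipyridyl disulfide) should turn the free acid into the activated 2-pyridyl thioester under neutral conditions that leave the methyl ester untouched.

Step 2
Reactants: 2 methyl 10-oxo-10-(pyridin-2-ylsulfanyl)decanoate; 3 pyrrole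
Product: 5 methyl 10-oxo-10-(1H-pyrrol-2-yl)decanoate, via pyrrol-1-ylmagnesium bromide 4 (not isolated)
Conditions: 3 (3 equiv), EtMgBr, THF/toluene, 0 °C; then 2, −78 °C; H2O quench
Reagents that add atoms: none
Why: This is the C2-acylation of a pyrrolylmagnesium halide by a 2-pyridyl thioester, in which magnesium chelation between the thioester oxygen and the pyridine nitrogen should activate the acyl group and direct it to C2 instead of nitrogen, while the weakly nucleophilic reagent should spare the methyl ester at −78 °C.

Step 3
Reactants: 5 methyl 10-oxo-10-(1H-pyrrol-2-yl)decanoate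
Product: 6 10-(1H-pyrrol-2-yl)decan-1-ol
Conditions: LiAlH4 (excess), THF, 0 °C → reflux; then H2O
Reagents that add atoms: none
Why: LiAlH4 should reduce the ester to the primary alcohol and also deoxygenate the 2-acylpyrrole to the 2-alkylpyrrole (hydride addition, nitrogen-assisted loss of the aluminate oxygen from the N-metallated carbinol, second hydride addition), which is the known reductive deoxygenation of 2-acylpyrroles.

Step 4
Reactants: 6 10-(1H-pyrrol-2-yl)decan-1-ol
Product: 7 10-(1H-pyrrol-2-yl)decanal
Conditions: SO3·pyridine, DMSO, Et3N, CH2Cl2, 0 °C; used at once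
Reagents that add atoms: none
Why: The Parikh–Doering oxidation (activated DMSO) should stop at the aldehyde under basic, non-acidic conditions and uses no halogenating or hypervalent-iodine oxidant that could attack the electron-rich pyrrole.

Step 5
Reactants: 8 (Z)-hex-3-ene-1,6-diol
Product: 9 (Z)-1,6-dibromohex-3-ene
Conditions: CBr4, PPh3, CH2Cl2, 0 °C → rt
Reagents that add atoms: carbon tetrabromide, BrC(Br)(Br)Br
Why: The Appel reaction should replace both primary hydroxyl groups by SN2 attack of bromide on the alkoxyphosphonium ions without touching the Z-alkene.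

Step 6
Reactants: 9 (Z)-1,6-dibromohex-3-ene
Product: 10 (Z)-hex-3-ene-1,6-diylbis(triphenylphosphonium) dibromide
Conditions: PPh3 (2.5 equiv), MeCN, reflux
Reagents that add atoms: triphenylphosphine, c1ccccc1P(c1ccccc1)c1ccccc1
Why: Double SN2 quaternisation of PPh3 by the two primary homoallylic bromides should give the crystalline bis-phosphonium salt with the Z-alkene intact.

Step 7
Reactants: 10 (Z)-hex-3-ene-1,6-diylbis(triphenylphosphonium) dibromide; 7 10-(1H-pyrrol-2-yl)decanal; 11 propanal
Product: 14 2-[(10Z,13Z,16Z)-nonadeca-10,13,16-trien-1-yl]-1H-pyrrole, via hexenediyl bis-ylide 12 (not isolated), via dienyl mono-ylide 13 (not isolated)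
Conditions: 10 (2 equiv), NaN(SiMe3)2 (4 equiv), THF, −78 → −20 °C; then 7 (1 equiv, slow addition), −78 °C; then 11 (excess), −78 °C → rt
Reagents that add atoms: none
Why: NaN(SiMe3)2 removes one α-proton at each phosphonium centre of 10 to give the lithium-free bis-ylide 12; slow addition of 7 as the limiting component lets one ylide terminus add to the aldehyde through a kinetically formed cis-oxaphosphetane whose syn-cycloreversion releases Ph3P=O and the Z C10'=C11' alkene, leaving mono-ylide 13, which excess propanal then converts in the same way into the Z C16'=C17' alkene. The closest known reaction type is the double Z-selective Wittig olefination of this bis-ylide with aldehydes to give all-Z skipped trienes, here run with two different aldehydes in sequence. No ring is closed and no stereocentre is created; the C13'=C14' Z-alkene is carried in unchanged from 10. Z geometry at both new alkenes should follow from the non-stabilised ylide with a sodium counter-ion and no lithium salt at −78 °C reacting with unbranched aliphatic aldehydes. Cross-coupling over homo-coupling should follow from inverse addition of 7 to a two-fold excess of 12, and the two symmetrical by-products (the volatile, pyrrole-free C12 triene from double capping with propanal and the bis-pyrrole triene with two N–H groups) should differ clearly in polarity from 14 with its single N–H. The unprotected pyrrole N–H can only exchange a proton reversibly with ylide, which the excess of 12 absorbs.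

Step 8
Reactants: 14 2-[(10Z,13Z,16Z)-nonadeca-10,13,16-trien-1-yl]-1H-pyrrole
Product: 16 5-[(10Z,13Z,16Z)-nonadeca-10,13,16-trien-1-yl]-1H-pyrrole-2-carbaldehyde (the target), via pyrrolylmethylidene dimethyliminium chloride 15 (not isolated)
Conditions: POCl3, DMF, ClCH2CH2Cl, 0 °C → rt; then aq. NaOAc, rt
Reagents that add atoms: N,N-dimethylformamide, CN(C)C=O; water, O
Why: Vilsmeier–Haack formylation should take place at the only free α-carbon (C5) of the 2-alkylpyrrole, since the chloroiminium electrophile does not attack isolated Z-alkenes at 0 °C, and buffered hydrolysis of iminium salt 15 should release the aldehyde.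

**Compound list**
1 | monomethyl sebacate (10-methoxy-10-oxodecanoic acid) | COC(=O)CCCCCCCCC(=O)O | starting material
2 | methyl 10-oxo-10-(pyridin-2-ylsulfanyl)decanoate | COC(=O)CCCCCCCCC(=O)Sc1ccccn1 | intermediate
3 | pyrrole | c1cc[nH]c1 | starting material
4 | pyrrol-1-ylmagnesium bromide | Br[Mg]n1cccc1 | intermediate
5 | methyl 10-oxo-10-(1H-pyrrol-2-yl)decanoate | COC(=O)CCCCCCCCC(=O)c1ccc[nH]1 | intermediate
6 | 10-(1H-pyrrol-2-yl)decan-1-ol | OCCCCCCCCCCc1ccc[nH]1 | intermediate
7 | 10-(1H-pyrrol-2-yl)decanal | O=CCCCCCCCCCc1ccc[nH]1 | intermediate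
8 | (Z)-hex-3-ene-1,6-diol | OCC/C=C\CCO | starting material
9 | (Z)-1,6-dibromohex-3-ene | BrCC/C=C\CCBr | intermediate
10 | (Z)-hex-3-ene-1,6-diylbis(triphenylphosphonium) dibromide | c1ccccc1[P+](c1ccccc1)(c1ccccc1)CC/C=C\CC[P+](c1ccccc1)(c1ccccc1)c1ccccc1.[Br-].[Br-] | intermediate
11 | propanal | CCC=O | starting material
12 | (Z)-hex-3-ene-1,6-diylidenebis(triphenylphosphorane) | c1ccccc1P(c1ccccc1)(c1ccccc1)=CC/C=C\CC=P(c1ccccc1)(c1ccccc1)c1ccccc1 | intermediate
13 | [(3Z,6Z)-16-(1H-pyrrol-2-yl)hexadeca-3,6-dien-1-ylidene]triphenylphosphorane | c1ccccc1P(c1ccccc1)(c1ccccc1)=CC/C=C\C/C=C\CCCCCCCCCc1ccc[nH]1 | intermediate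
14 | 2-[(10Z,13Z,16Z)-nonadeca-10,13,16-trien-1-yl]-1H-pyrrole | CC/C=C\C/C=C\C/C=C\CCCCCCCCCc1ccc[nH]1 | intermediate
15 | N,N-dimethyl-1-{5-[(10Z,13Z,16Z)-nonadeca-10,13,16-trien-1-yl]-1H-pyrrol-2-yl}methaniminium chloride | C[N+](C)=Cc1ccc(CCCCCCCCC/C=C\C/C=C\C/C=C\CC)[nH]1.[Cl-] | intermediate
16 | 5-[(10Z,13Z,16Z)-nonadeca-10,13,16-trien-1-yl]-1H-pyrrole-2-carbaldehyde (mycalazal 20) | CC/C=C\C/C=C\C/C=C\CCCCCCCCCc1ccc(C=O)[nH]1 | target

**Step count**
Total: 8 steps. Longest linear sequence: 6 steps (steps 1, 2, 3, 4, 7, 8); the bis-phosphonium branch (steps 5, 6) joins at step 7.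

**Steps most likely to fail**

1. Step 7. Two molecules of 7 may cap one bis-ylide, ylide titre may be lost by proton transfer from the pyrrole N–H, and Z-selectivity may erode if the oxaphosphetanes equilibrate. Fallback, from 7 back to 14: a two-component Wittig in which both remaining Z-alkenes are already in the ylide. Purchased (3Z,6Z)-nona-3,6-dien-1-ol (CC/C=C\C/C=C\CCO) would be brominated with CBr4/PPh3 to (3Z,6Z)-1-bromonona-3,6-diene F1. Heating F1 with PPh3 in MeCN would give [(3Z,6Z)-nona-3,6-dien-1-yl]triphenylphosphonium bromide F2. NaN(SiMe3)2 in THF at −78 °C would generate (3Z,6Z)-nona-3,6-dien-1-ylidenetriphenylphosphorane F3, to which 7 is added to form the Z C10'=C11' alkene of 14.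

2. Step 4. The electron-rich pyrrole ring may be degraded by the oxidant, and the free α-carbon of one molecule may condense with the new aldehyde of another under trace acid. Fallback, from 5 back to 7: the aldehyde is reached by reduction instead of oxidation. Wolff–Kishner reduction of 5 (N2H4·H2O, KOH, diethylene glycol, 200 °C) would pass through 10-hydrazinylidene-10-(1H-pyrrol-2-yl)decanoic acid F4 and give, with saponification of the ester, 10-(1H-pyrrol-2-yl)decanoic acid F5. Activation with 1,1'-carbonyldiimidazole and MeNHOMe·HCl would give N-methoxy-N-methyl-10-(1H-pyrrol-2-yl)decanamide F6. i-Bu2AlH in THF at −78 °C would reduce F6 to 7.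

3. Step 8. HCl released during formylation and hydrolysis may shift or hydrochlorinate the skipped Z-alkenes or oligomerise the pyrrole. Fallback, from 6 directly to 16: the formyl group is installed before the triene exists. Excess POCl3/DMF on 6 would formylate C5 and O-formylate the alcohol, giving after aqueous work-up 10-(5-formyl-1H-pyrrol-2-yl)decyl formate F7. Aqueous NaOH in MeOH would cleave the formate to 5-(10-hydroxydecyl)-1H-pyrrole-2-carbaldehyde F8. Dess–Martin periodinane, tolerated now that the ring is deactivated, would give 5-(10-oxodecyl)-1H-pyrrole-2-carbaldehyde F9. Adding F9 to slightly more than 2 equiv of the ylide F3 from the step 7 fallback at −78 °C should give 16: the first equivalent deprotonates the acidic N–H and turns the ring formyl group into an unreactive vinylogous formamide anion, and the second olefinates only the aliphatic aldehyde.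

**Further compounds**
F1 | step 7 | (3Z,6Z)-1-bromonona-3,6-diene | CC/C=C\C/C=C\CCBr
F2 | step 7 | [(3Z,6Z)-nona-3,6-dien-1-yl]triphenylphosphonium bromide | CC/C=C\C/C=C\CC[P+](c1ccccc1)(c1ccccc1)c1ccccc1.[Br-]
F3 | step 7 | (3Z,6Z)-nona-3,6-dien-1-ylidenetriphenylphosphorane | CC/C=C\C/C=C\CC=P(c1ccccc1)(c1ccccc1)c1ccccc1
F4 | step 4 | 10-hydrazinylidene-10-(1H-pyrrol-2-yl)decanoic acid (C=N geometry not defined) | NN=C(CCCCCCCCC(=O)O)c1ccc[nH]1
F5 | step 4 | 10-(1H-pyrrol-2-yl)decanoic acid | OC(=O)CCCCCCCCCc1ccc[nH]1
F6 | step 4 | N-methoxy-N-methyl-10-(1H-pyrrol-2-yl)decanamide | CON(C)C(=O)CCCCCCCCCc1ccc[nH]1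
F7 | step 8 | 10-(5-formyl-1H-pyrrol-2-yl)decyl formate | O=COCCCCCCCCCCc1ccc(C=O)[nH]1
F8 | step 8 | 5-(10-hydroxydecyl)-1H-pyrrole-2-carbaldehyde | OCCCCCCCCCCc1ccc(C=O)[nH]1
F9 | step 8 | 5-(10-oxodecyl)-1H-pyrrole-2-carbaldehyde | O=CCCCCCCCCCc1ccc(C=O)[nH]1
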